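Readings and results were computed for an exercise; noise was put on by code.

Early on, the two earlier runs looked like one curve: ochre read 40% at 30.0 s and green read 41% at 15.0 s, so I began from reagent charge times time.

| flask | substrate | reagent | remark | time |
|---|---|---|---|---|
| ochre | 1 mM | 2.8 mM | run made earlier |  |
| green | 1 mM | 6.1 mM | run made earlier |  |
| dusk | 1.0 mM | 4.00 mM |  | 0.80 min |
| autumn | 1.0 mM | 2.00 mM |  | 2.5 min |

| run | time / s | target / % |
|---|---|---|
| ochre | 15.0 | 33 |
| ochre | 30.0 | 40 |
| ochre | 50.0 | 47 |
| ochre | 60.0 | 48 |
| ochre | 80.0 | 56 |
| green | 15.0 | 41 |
| green | 30.0 | 49 |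
| green | 50.0 | 55 |
| green | 60.0 | 59 |
| green | 80.0 | 58 |

(standard deviation of a reading: 1.5 percentage points)

- the winner by amount of target, in percent of the substrate charged; "neither" if no more than 2 percentage points parts them (dusk / autumn / neither)
- how much target is there at the end, in percent of the substrate charged: dusk
- how much target is there at the end, in percent of the substrate charged: autumn

But that product counts the whole charge as working, and each substrate that reacts takes one reagent. So I treated this draw as a correction, reading it from the last ochre reading as 0.560 mM per 1.0 mM of substrate, against 2.00 mM of reagent in autumn and 4.00 mM in dusk.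

The free dose is reagent charge less this draw, times time. It came to 2.75 mM·min for dusk and 3.60 mM·min for autumn, so autumn's lead fell from a factor 1.56 to 1.31.

Around those doses, ochre at 80.0 s (2.99 mM·min) read 56%, green at 30.0 s (2.77 mM·min) read 49%, and green at 50.0 s (4.62 mM·min) read 55%. Ochre's reading stood 7 percentage points above that first green reading at the two nearby doses, against a scatter of 1.5 points, so the free dose did not lay the two runs on one curve. Still, dusk's dose lay beside the green reading and autumn's between the other two, so I reckoned on dusk near 49.0% and autumn near 55.5%, with autumn ahead by 6.5 points.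

The forecast gave dusk 51%, autumn 56% and the win to autumn: “Autumn should win narrowly”.

The flasks gave 51.5% in dusk and 51.8% in autumn, so the answer was neither, and the autumn lead I had reckoned did not appear.

    substrate + reagent ⇌ adduct (K = 217 /M, k = 68.2 /M/s)
    2 reagent → homo dimer (k = 33.3 /M/s)
    adduct → side product (k = 0.0133 /s)
    adduct → target (k = 0.174 /s)

In autumn, the half-life of substrate by the forward step alone was 0.16 min at 0.0852 min but 5.0 min at 2.50 min, longer than the run, with 1.7% of the reagent, the limiting reagent, left. Autumn's free dose of 3.60 mM·min stands ahead of dusk's 2.75 mM·min, yet from 1.25 min to 2.50 min its substrate went from 49.1% to 44.0%.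

With 1.7 mM of substrate in a neighbour of autumn and the same percentage drawn, the free dose is 2.62 mM·min, below dusk's, so I expected less target. The neighbour gave 44.9%, less than dusk's 51.5%.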